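**Plan**

1. The δ-lactone ring of the target (ring O, C=O, CH2, bridgehead CH, decalin-bearing CH, acetal CH) is a fully reduced 5-substituted 2-pyranone whose C6 and C4 are spanned by the O–CH(CO2Me) unit. The retrosynthesis first adds back one ester carbon (CH–CO2Me from C(CO2Me)2), then cuts the acetal C–O and the bridgehead C–C bond together, leaving a flat 5-decalinyl-2-pyranone and dimethyl hydroxymalonate.
2. The pyranone is cut at C3–C4 and O1–C6 into malonic acid and the aminomethylene derivative of a decalinylacetaldehyde, whose CH2CHO arm comes from a vinyl group on the quaternary carbon.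
3. The decalin is cut at the allylic C–CH3 bond (SN2' methylation), the ring A C=C bond (aldol condensation), the quaternary C–CH2 bond (copper-catalysed allyl–alkyl coupling) and the ring-fusion C–vinyl bond (conjugate addition to 4,4-dimethylcyclohexenone).
4. Forward: ring B is the starting enone, ring A closes by aldol condensation, the pyranone by Knoevenagel condensation and lactonisation, and the oxolane bridge last; one ester is then removed.
5. Stereochemistry: the ring-fusion CH comes from Rh/(S)-BINAP, the quaternary carbon from a chiral copper–carbene catalyst, and the secondary methyl from a CBS-set carbinol by anti-SN2' transfer. The acetal, bridgehead and decalin-bearing CH come from the cascade (one-face tether, reversible protonation, chiral base), and the ester CH from equilibration to the exo ester.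

Key step: step 16

Assumption: the sense of induction of the chiral catalysts in steps 1, 6, 8 and 16 is assigned by analogy with their usual behaviour; where the opposite sense is found, the antipodal ligand is used.

**Route**

Step 1
Reactants: 1 4,4-dimethylcyclohex-2-en-1-one
Product: 2 (S)-4,4-dimethyl-3-vinylcyclohexan-1-one
Conditions: CH2=CHBF3K (2 equiv), [Rh(cod)2]BF4 (3 mol%), (S)-BINAP (3.3 mol%), PhMe/H2O, 100 °C
Reagents that add atoms: potassium vinyltrifluoroborate, C=C[B-](F)(F)F.[K+]
Why: Rhodium-catalysed asymmetric 1,4-addition (Hayashi–Miyaura type) of an alkenylboron reagent; the (S)-BINAP complex should deliver the vinyl group to the enone face that gives the (S)-ketone, as it does with cyclohexenone.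

Step 2
Reactants: 2 vinyl ketone
Product: 3 (S)-8,8-dimethyl-7-vinyl-1,4-dioxaspiro[4.5]decane
Conditions: HOCH2CH2OH, p-TsOH (cat.), PhH, reflux (Dean–Stark)
Reagents that add atoms: ethylene glycol, OCCO
Why: Acid-catalysed ketalisation protects the ketone against the borane and the alkoxide base of step 6.

Step 3
Reactants: 4 1,1-dimethoxypropan-2-one
Product: 5 ethyl (E)-4,4-dimethoxy-3-methylbut-2-enoate
Conditions: (EtO)2P(O)CH2CO2Et, NaH, THF, 0 → 25 °C
Reagents that add atoms: triethyl phosphonoacetate, CCOC(=O)CP(=O)(OCC)OCC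
Why: Horner–Wadsworth–Emmons olefination of the α-acetal ketone should favour the E ester (ester trans to the acetal carbon), which is separated from the Z isomer by chromatography.

Step 4
Reactants: 5 E ester
Product: 6 (E)-4,4-dimethoxy-3-methylbut-2-en-1-ol
Conditions: DIBAL-H (2.2 equiv), CH2Cl2, −78 °C
Reagents that add atoms: none
Why: DIBAL-H reduces the conjugated ester to the allylic alcohol by 1,2-reduction, leaving alkene geometry and acetal untouched.

Step 5
Reactants: 6 allylic alcohol
Product: 7 (E)-4-chloro-1,1-dimethoxy-2-methylbut-2-ene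
Conditions: NCS, Me2S, CH2Cl2, −20 → 0 °C
Reagents that add atoms: N-chlorosuccinimide, ClN1C(=O)CCC1=O
Why: Corey–Kim chlorination converts the primary allylic alcohol into the chloride under near-neutral conditions that keep the acetal and the E geometry.

Step 6
Reactants: 3 vinyl ketal (1.2 equiv); 7 allyl chloride
Product: 9 (R)-7-[(S)-3-(dimethoxymethyl)-3-methylpent-4-en-1-yl]-8,8-dimethyl-1,4-dioxaspiro[4.5]decane, via B-alkyl-9-BBN 8 (not isolated)
Conditions: 9-BBN-H (1.1 equiv), THF, 60 °C; then 7, CuCl (10 mol%), chiral imidazolinium chloride (carbene precursor, 12 mol%), KOMe, THF/1,4-dioxane, 25 °C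
Reagents that add atoms: none
Why: Anti-Markovnikov hydroboration gives the primary alkylborane, which after boron-to-copper transfer attacks the γ-carbon of the γ,γ-disubstituted allyl chloride (copper-catalysed SN2' allyl–alkyl coupling); the chiral carbene ligand selects the alkene face, so the quaternary carbon with its new vinyl group is set by the catalyst and not by the remote ring stereocentre.

Step 7
Reactants: 9 ketal acetal
Product: 11 (4aS,7S)-4,4,7-trimethyl-7-vinyl-3,4,4a,5,6,7-hexahydronaphthalen-1(2H)-one, via keto aldehyde 10 (not isolated)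
Conditions: 1 M aq. HCl, THF, 25 °C; then piperidine, AcOH (cat.), PhMe, 80 °C
Reagents that add atoms: water, O
Why: Hydrolysis frees the ring ketone and the non-enolisable quaternary aldehyde, and intramolecular aldol condensation (6-enolexo, the only six-membered option) of the ketone α-CH2 onto the aldehyde closes ring A; dehydration can only give the conjugated exocyclic enone.

Step 8
Reactants: 11 bicyclic enone
Product: 12 (1S,4aS,7S)-4,4,7-trimethyl-7-vinyl-1,2,3,4,4a,5,6,7-octahydronaphthalen-1-ol
Conditions: (R)-Me-CBS (20 mol%), catecholborane (1.5 equiv), PhMe, −78 °C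
Reagents that add atoms: none
Why: Corey–Bakshi–Shibata reduction distinguishes the α-branched alkenyl flank from the CH2 flank of the enone carbonyl and should give the (S)-carbinol under reagent control; catecholborane does not hydroborate the vinyl group at this temperature.

Step 9
Reactants: 12 allylic alcohol
Product: 13 (1S,4aS,7S)-4,4,7-trimethyl-7-vinyl-1,2,3,4,4a,5,6,7-octahydronaphthalen-1-yl pyridine-2-carboxylate
Conditions: picolinic acid, EDC·HCl, DMAP (cat.), CH2Cl2, 25 °C
Reagents that add atoms: picolinic acid, OC(=O)c1ccccn1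
Why: Carbodiimide (Steglich-type) esterification installs the chelating picolinate leaving group without touching the allylic stereocentre.

Step 10
Reactants: 13 allylic picolinate
Product: 14 (1S,2S,4aS)-1,2,5,5-tetramethyl-2-vinyl-1,2,3,4,4a,5,6,7-octahydronaphthalene
Conditions: MeMgBr (3 equiv), CuBr·SMe2 (1.5 equiv), THF, −40 → 0 °C
Reagents that add atoms: methylmagnesium bromide, C[Mg]Br
Why: Copper-mediated anti-SN2' substitution of the magnesium-chelated picolinate puts the methyl on the exocyclic alkene carbon from the face opposite the C–O bond (1,3-chirality transfer from the carbinol of step 8, methyl cis to the neighbouring quaternary methyl) and moves the double bond into ring B.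

Step 11
Reactants: 14 vinyl decalin
Product: 16 2-[(1S,2S,4aS)-1,2,5,5-tetramethyl-1,2,3,4,4a,5,6,7-octahydronaphthalen-2-yl]ethan-1-ol, via B-alkyl-9-BBN 15 (not isolated)
Conditions: 9-BBN-H, THF, 60 °C; then NaOH, H2O2, 0 → 25 °C
Reagents that add atoms: hydrogen peroxide, OO
Why: Hydroboration–oxidation; 9-BBN takes the monosubstituted vinyl group in the anti-Markovnikov sense and leaves the hindered trisubstituted ring alkene.

Step 12
Reactants: 16 primary alcohol
Product: 17 2-[(1S,2S,4aS)-1,2,5,5-tetramethyl-1,2,3,4,4a,5,6,7-octahydronaphthalen-2-yl]acetaldehyde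
Conditions: Dess–Martin periodinane, NaHCO3, CH2Cl2, 0 → 25 °C
Reagents that add atoms: none
Why: Dess–Martin oxidation stops at the aldehyde and does not affect the alkene.

Step 13
Reactants: 17 decalinylacetaldehyde
Product: 18 (Z)-3-(dimethylamino)-2-[(1R,2R,4aS)-1,2,5,5-tetramethyl-1,2,3,4,4a,5,6,7-octahydronaphthalen-2-yl]prop-2-enal
Conditions: t-BuOCH(NMe2)2 (1.5 equiv), PhMe, 100 °C
Reagents that add atoms: tert-butoxybis(dimethylamino)methane, CN(C)C(OC(C)(C)C)N(C)C
Why: Aminomethylenation of the aldehyde α-CH2 with the aminal ester gives the 2-substituted 3-(dimethylamino)acrolein, a protected malondialdehyde; the neopentyl position disfavours self-aldol reaction.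

Step 14
Reactants: 18 aminoacrolein; 19 malonic acid
Product: 21 2-oxo-5-[(1R,2R,4aS)-1,2,5,5-tetramethyl-1,2,3,4,4a,5,6,7-octahydronaphthalen-2-yl]-2H-pyran-3-carboxylic acid, via alkylidenemalonic acid 20 (not isolated)
Conditions: malonic acid (3 equiv), pyridine, AcOH, 90 °C
Reagents that add atoms: none
Why: Knoevenagel condensation at the vinylogous formamide aldehyde, then addition of a carboxyl oxygen to the iminium carbon and loss of dimethylamine, closes the six-membered lactone and gives the aromatic 2-pyranone with the second carboxyl at C3.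

Step 15
Reactants: 21 pyranone acid
Product: 22 5-[(1R,2R,4aS)-1,2,5,5-tetramethyl-1,2,3,4,4a,5,6,7-octahydronaphthalen-2-yl]-2H-pyran-2-one
Conditions: Ag2CO3 (10 mol%), AcOH (5 mol%), DMSO, 120 °C
Reagents that add atoms: none
Why: Silver-catalysed protodecarboxylation of the 2-oxo-pyran-3-carboxylic acid removes the C3 carboxyl under conditions that do not isomerise the trisubstituted alkene.

Step 16
Reactants: 22 5-decalinyl-2-pyranone; 23 dimethyl 2-hydroxymalonate
Product: 25 dimethyl (1S,5R,8R)-3-oxo-8-[(1S,2R,4aS)-1,2,5,5-tetramethyl-1,2,3,4,4a,5,6,7-octahydronaphthalen-2-yl]-2,7-dioxabicyclo[3.2.1]octane-6,6-dicarboxylate, via oxa-adduct 24 (not isolated)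
Conditions: 23 (3 equiv), chiral bifunctional iminophosphorane–thiourea base (10 mol%), 4 Å MS, PhMe (1 M), 0 → 25 °C
Reagents that add atoms: none
Why: Proposed new method: the catalyst-bound alkoxide of 23 adds to C6 of the pyranone (oxa-1,6-addition), the dienolate is protonated at C5 to the conjugated 6-alkoxy-5,6-dihydropyranone 24, and the malonate carbon then adds to C4 in a 5-exo-trig Michael closure that forms the oxolane bridge; the closest known reaction types are heteroatom 1,6-additions to 2-pyranones and base-catalysed oxa-Michael/Michael annulations of hydroxymalonates with enones. The acetal and bridgehead centres are set together because the two-atom O–C tether can only span C6 and C4 on one face of the ring. The decalin-bearing centre is set by reversible protonation at C5, the closure going through the epimer that keeps the decalin trans to both new bonds and away from the incoming geminal diester. The sense of the new bicycle relative to the decalin is left to the chiral base (antipode taken if it is the matched one), and the diastereomers should be separable. Oxygen-before-carbon regiochemistry is secured by the hindrance at C6 next to the quaternary carbon and by reversibility of every step except the C–C closure; the excess protic partner in a non-polar solvent should protonate the dienolate before it can open to a dienoate.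

Step 17
Reactants: 25 geminal diester
Product: 26 methyl (1S,5R,6S,8R)-3-oxo-8-[(1S,2R,4aS)-1,2,5,5-tetramethyl-1,2,3,4,4a,5,6,7-octahydronaphthalen-2-yl]-2,7-dioxabicyclo[3.2.1]octane-6-carboxylate
Conditions: LiCl (3 equiv), H2O (2 equiv), DMSO, 130 °C
Reagents that add atoms: none
Why: Krapcho demethoxycarbonylation: chloride demethylates one ester, the carboxylate loses CO2 and the ester enolate is protonated from the open exo face, which should leave the remaining ester endo (26) as the main epimer beside some 27.

Step 18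
Reactants: 26 endo ester (with any 27 from step 17)
Product: 27 methyl (1S,5R,6R,8R)-3-oxo-8-[(1S,2R,4aS)-1,2,5,5-tetramethyl-1,2,3,4,4a,5,6,7-octahydronaphthalen-2-yl]-2,7-dioxabicyclo[3.2.1]octane-6-carboxylate
Conditions: KHMDS (0.3 equiv), THF, −40 → −20 °C; then AcOH
Reagents that add atoms: none
Why: Base-mediated epimerisation α to the ester: the endo ester lies under the lactone bridge beside its CH2 and ring oxygen, so reversible deprotonation by a sub-stoichiometric, non-nucleophilic amide base should shift the mixture to the less hindered exo ester; the other centres of the bicycle are not acidic or are locked at bridgeheads.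

**Compound list**

1 | 4,4-dimethylcyclohex-2-en-1-one | CC1(C)CCC(=O)C=C1 | starting material
2 | (S)-4,4-dimethyl-3-vinylcyclohexan-1-one | C=C[C@@H]1CC(=O)CCC1(C)C | intermediate
3 | (S)-8,8-dimethyl-7-vinyl-1,4-dioxaspiro[4.5]decane | C=C[C@@H]1CC2(OCCO2)CCC1(C)C | intermediate
4 | 1,1-dimethoxypropan-2-one | CC(=O)C(OC)OC | starting material
5 | ethyl (E)-4,4-dimethoxy-3-methylbut-2-enoate | CCOC(=O)/C=C(\C)C(OC)OC | intermediate
6 | (E)-4,4-dimethoxy-3-methylbut-2-en-1-ol | OC/C=C(\C)C(OC)OC | intermediate
7 | (E)-4-chloro-1,1-dimethoxy-2-methylbut-2-ene | ClC/C=C(\C)C(OC)OC | intermediate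
8 | 9-{2-[(R)-8,8-dimethyl-1,4-dioxaspiro[4.5]decan-7-yl]ethyl}-9-borabicyclo[3.3.1]nonane | C1CC2CCCC(C1)B2CC[C@@H]3CC4(OCCO4)CCC3(C)C | intermediate (not isolated)
9 | (R)-7-[(S)-3-(dimethoxymethyl)-3-methylpent-4-en-1-yl]-8,8-dimethyl-1,4-dioxaspiro[4.5]decane | C=C[C@](C(OC)OC)(C)CC[C@@H]1CC2(OCCO2)CCC1(C)C | intermediate
10 | (S)-2-{2-[(R)-2,2-dimethyl-5-oxocyclohexyl]ethyl}-2-methylbut-3-enal | C=C[C@](C=O)(C)CC[C@@H]1CC(=O)CCC1(C)C | intermediate (not isolated)
11 | (4aS,7S)-4,4,7-trimethyl-7-vinyl-3,4,4a,5,6,7-hexahydronaphthalen-1(2H)-one | C=C[C@]1(C)CC[C@@H]2C(C(=O)CCC2(C)C)=C1 | intermediate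
12 | (1S,4aS,7S)-4,4,7-trimethyl-7-vinyl-1,2,3,4,4a,5,6,7-octahydronaphthalen-1-ol | C=C[C@]1(C)CC[C@@H]2C([C@@H](O)CCC2(C)C)=C1 | intermediate
13 | (1S,4aS,7S)-4,4,7-trimethyl-7-vinyl-1,2,3,4,4a,5,6,7-octahydronaphthalen-1-yl pyridine-2-carboxylate | C=C[C@]1(C)CC[C@@H]2C([C@@H](OC(=O)c3ccccn3)CCC2(C)C)=C1 | intermediate
14 | (1S,2S,4aS)-1,2,5,5-tetramethyl-2-vinyl-1,2,3,4,4a,5,6,7-octahydronaphthalene | C=C[C@]1(C)CC[C@@H]2C(=CCCC2(C)C)[C@H]1C | intermediate
15 | 9-{2-[(1S,2R,4aS)-1,2,5,5-tetramethyl-1,2,3,4,4a,5,6,7-octahydronaphthalen-2-yl]ethyl}-9-borabicyclo[3.3.1]nonane | C1CC2CCCC(C1)B2CC[C@]3(C)CC[C@@H]4C(=CCCC4(C)C)[C@H]3C | intermediate (not isolated)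
16 | 2-[(1S,2S,4aS)-1,2,5,5-tetramethyl-1,2,3,4,4a,5,6,7-octahydronaphthalen-2-yl]ethan-1-ol | OCC[C@]1(C)CC[C@@H]2C(=CCCC2(C)C)[C@H]1C | intermediate
17 | 2-[(1S,2S,4aS)-1,2,5,5-tetramethyl-1,2,3,4,4a,5,6,7-octahydronaphthalen-2-yl]acetaldehyde | O=CC[C@]1(C)CC[C@@H]2C(=CCCC2(C)C)[C@H]1C | intermediate
18 | (Z)-3-(dimethylamino)-2-[(1R,2R,4aS)-1,2,5,5-tetramethyl-1,2,3,4,4a,5,6,7-octahydronaphthalen-2-yl]prop-2-enal | CN(C)/C=C(\C=O)[C@]1(C)CC[C@@H]2C(=CCCC2(C)C)[C@H]1C | intermediate
19 | malonic acid | OC(=O)CC(=O)O | starting material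
20 | 2-{(E)-3-(dimethylamino)-2-[(1R,2R,4aS)-1,2,5,5-tetramethyl-1,2,3,4,4a,5,6,7-octahydronaphthalen-2-yl]prop-2-en-1-ylidene}malonic acid | CN(C)/C=C(\C=C(C(=O)O)C(=O)O)[C@]1(C)CC[C@@H]2C(=CCCC2(C)C)[C@H]1C | intermediate (not isolated)
21 | 2-oxo-5-[(1R,2R,4aS)-1,2,5,5-tetramethyl-1,2,3,4,4a,5,6,7-octahydronaphthalen-2-yl]-2H-pyran-3-carboxylic acid | OC(=O)C1=CC(=COC1=O)[C@]2(C)CC[C@@H]3C(=CCCC3(C)C)[C@H]2C | intermediate
22 | 5-[(1R,2R,4aS)-1,2,5,5-tetramethyl-1,2,3,4,4a,5,6,7-octahydronaphthalen-2-yl]-2H-pyran-2-one | O=C1C=CC(=CO1)[C@]2(C)CC[C@@H]3C(=CCCC3(C)C)[C@H]2C | intermediate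
23 | dimethyl 2-hydroxymalonate | COC(=O)C(O)C(=O)OC | starting material
24 | dimethyl 2-{[(2S,3R)-6-oxo-3-[(1S,2R,4aS)-1,2,5,5-tetramethyl-1,2,3,4,4a,5,6,7-octahydronaphthalen-2-yl]-3,6-dihydro-2H-pyran-2-yl]oxy}malonate | COC(=O)C(C(=O)OC)O[C@H]1OC(=O)C=C[C@@H]1[C@]2(C)CC[C@@H]3C(=CCCC3(C)C)[C@H]2C | intermediate (not isolated)
25 | dimethyl (1S,5R,8R)-3-oxo-8-[(1S,2R,4aS)-1,2,5,5-tetramethyl-1,2,3,4,4a,5,6,7-octahydronaphthalen-2-yl]-2,7-dioxabicyclo[3.2.1]octane-6,6-dicarboxylate | COC(=O)C1(C(=O)OC)O[C@H]2OC(=O)C[C@@H]1[C@@H]2[C@]3(C)CC[C@@H]4C(=CCCC4(C)C)[C@H]3C | intermediate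
26 | methyl (1S,5R,6S,8R)-3-oxo-8-[(1S,2R,4aS)-1,2,5,5-tetramethyl-1,2,3,4,4a,5,6,7-octahydronaphthalen-2-yl]-2,7-dioxabicyclo[3.2.1]octane-6-carboxylate | COC(=O)[C@H]1O[C@H]2OC(=O)C[C@@H]1[C@@H]2[C@]3(C)CC[C@@H]4C(=CCCC4(C)C)[C@H]3C | intermediate
27 | methyl (1S,5R,6R,8R)-3-oxo-8-[(1S,2R,4aS)-1,2,5,5-tetramethyl-1,2,3,4,4a,5,6,7-octahydronaphthalen-2-yl]-2,7-dioxabicyclo[3.2.1]octane-6-carboxylate | COC(=O)[C@@H]1O[C@H]2OC(=O)C[C@@H]1[C@@H]2[C@]1(C)CC[C@@H]2C(=CCCC2(C)C)[C@H]1C | target

**Count and risks**

Total step count: 18. Longest linear sequence: 16 steps (4 → 27; 15 steps from 1).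

Steps most likely to fail:

1. Step 16 (proposed new method). The alkoxide may not add to the unactivated pyranone, the dienolate may open to a dienoate instead of being protonated at C5, or the catalyst may give poor facial selectivity relative to the decalin. The fallback uses known reactions, sets out from aldehyde 17 and rejoins the route at 26. Aldehyde 17 would be silylated (TBSOTf, Et3N, CH2Cl2) to the (Z)-tert-butyldimethylsilyl enol ether F1. Mukaiyama–Michael addition of F1 to methyl (S)-5-oxo-2,5-dihydrofuran-2-carboxylate F2 (made from L-glutamic acid) with BF3·OEt2 in CH2Cl2 at −78 °C, anti to the ester, should give the lactone aldehyde F3. Mild acid (PPTS, wet toluene, 60 °C) should then transfer the lactone: the ring oxygen adds to the aldehyde and the freed carboxyl closes onto the lactol, while the epimerisable formyl-bearing carbon settles. This gives the endo ester 26 before step 18, with the configuration of the bicycle relative to the decalin coming from the chiral-pool butenolide.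

2. Step 18. The amide base may open the lactone acetal or trigger retro-Michael loss of the glycolate unit back to 22 instead of clean epimerisation. The fallback sets out from 26 and rejoins at 27. Camphorsulfonic acid in methanol at 25 °C should open 26 to the monocyclic methyl acetal diester with the ring ester cis to the CH2CO2Me arm, F4. NaOMe in MeOH, to which the acetal is inert, should equilibrate the ester-bearing carbon to the trans isomer F5. PPTS in wet toluene at 60 °C should then reclose the lactone acetal with loss of methanol to give 27.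

3. Step 17. The lactone acetal may be hydrolysed or degraded in hot wet DMSO with chloride before the malonate is dealkylated. The fallback sets out from 25 and rejoins at 26. The less hindered exo ester would be cleaved with Me3SnOH in 1,2-dichloroethane at 70 °C to the half acid F6, which as a malonic half acid should lose CO2 on warming in toluene at 90 °C to give 26 before step 18.

**Further compounds**

F1 | step 16 | (Z)-tert-butyldimethylsilyl enol ether of aldehyde 17 | CC(C)(C)[Si](C)(C)O/C=C\[C@]1(C)CC[C@@H]2C(=CCCC2(C)C)[C@H]1C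
F2 | step 16 | methyl (S)-5-oxo-2,5-dihydrofuran-2-carboxylate | COC(=O)[C@H]1OC(=O)C=C1
F3 | step 16 | methyl (2S)-5-oxo-3-(1-decalinyl-2-oxoethyl)tetrahydrofuran-2-carboxylate, side chain trans to the ester, decalinyl as in 17 | COC(=O)[C@H]1OC(=O)C[C@@H]1[C@@H](C=O)[C@]2(C)CC[C@@H]3C(=CCCC3(C)C)[C@H]2C
F4 | step 18 | methyl 5-methoxy-3-(2-methoxy-2-oxoethyl)-4-decalinyltetrahydrofuran-2-carboxylate, ring ester cis to the CH2CO2Me arm | COC(=O)[C@H]1O[C@H](OC)[C@@H]([C@]2(C)CC[C@@H]3C(=CCCC3(C)C)[C@H]2C)[C@H]1CC(=O)OC
F5 | step 18 | methyl 5-methoxy-3-(2-methoxy-2-oxoethyl)-4-decalinyltetrahydrofuran-2-carboxylate, ring ester trans to the CH2CO2Me arm | COC(=O)[C@@H]1O[C@H](OC)[C@@H]([C@]2(C)CC[C@@H]3C(=CCCC3(C)C)[C@H]2C)[C@H]1CC(=O)OC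
F6 | step 17 | exo half acid of 25: 6-endo-(methoxycarbonyl)-3-oxo-8-decalinyl-2,7-dioxabicyclo[3.2.1]octane-6-exo-carboxylic acid | OC(=O)[C@]1(C(=O)OC)O[C@H]2OC(=O)C[C@@H]1[C@@H]2[C@]3(C)CC[C@@H]4C(=CCCC4(C)C)[C@H]3C
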